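- The pitfall is to interpolate between percentages. At 120 min dawn's ring reads 51.1 % and spring's 19.5 %, yet percent hides what a larger charge adds. So I count ring, crystals included, in molar and charge in decades: from dawn to spring the charge rises 1.23 decades, and by these readings [ring] rises by a factor of 6.49.

| flask | substrate | remark | time |
|---|---|---|---|
| dawn | 0.10 M | run made earlier |  |
| spring | 1.7 M | run made earlier |  |
| green | 0.60 M |  | 2.0 h |
| violet | 0.080 M |  | 2.0 h |
| blue | 1.2 M |  | 2.0 h |
| grey | 0.31 M |  | 2.0 h |

| run | time / min | ring / % | substrate / % |
|---|---|---|---|
| dawn | 6.00 | 40.7 | 44.0 |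
| dawn | 20.0 | 57.9 | 17.9 |
| dawn | 30.0 | 59.2 | 13.8 |
| dawn | 50.0 | 58.7 | 11.1 |
| dawn | 80.0 | 55.5 | 10.8 |
| dawn | 90.0 | 54.3 | 10.5 |
| dawn | 120 | 51.1 | 9.8 |
| spring | 6.00 | 16.9 | 10.6 |
| spring | 20.0 | 19.1 | 1.9 |
| spring | 30.0 | 19.3 | 1.5 |
| spring | 50.0 | 19.7 | 0.1 |
| spring | 80.0 | 19.9 | 0.6 |
| spring | 90.0 | 19.0 | 0.5 |
| spring | 120 | 19.5 | 0.5 |

(standard deviation of a reading: 0.3 percentage points)

- in percentages every species weighs as the substrate in it: one open dimer or side product counts as two
- for ring the crystals are counted in
- as a solid, counted per litre of solution: crystals
- on the list of suspects stand: substrate <-> ring; 2 substrate -> open dimer; substrate + ring -> side product; crystals <-> ring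

- the flasks by amount of ring, in percent of the substrate charged, highest first, at 2.0 h (green / violet / blue / grey)
- the amount of ring, in percent of the substrate charged of the flask you put first, at 2.0 h
- the amount of ring, in percent of the substrate charged of the flask you put last, at 2.0 h

- My rule: if ring forms at first order and open dimer at second order from the same substrate, substrate goes to ring with the share a/(a + [substrate]), the momentary selectivity, where a is a [substrate] I fit from the readings, at which the two steps would use substrate equally. Summing that share as [substrate] falls from the charge c to zero gives [ring] = a·ln(1 + c/a).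
- Spring's reading at 120 min gives [ring] = 0.332 M. I guess a as dawn's charge and solve the rule for a repeatedly, which gives 0.115 M, then 0.120 M, then 0.122 M. By the rule, far above this ring scale, each decade of charge adds 0.280 M of ring.
- My doubt is that dawn then comes out at 73.0 %, well above its reading at 120 min. But at 30.0 min dawn's ring plus substrate reads 73.0 %, so I take the rule to count that pair before later loss. After that, dawn's ring drops 8.1 percentage points, while spring's stays between 19.0 % and 19.9 %.
- Blue's rule value, 0.291 M, lies near spring's [ring], so I treat blue like spring and expect 24.2 %.
- Violet's charge lies near dawn's, so I scale its rule value by dawn's kept fraction, 0.700, and get 53.8 %. This is my weakest figure, since it carries dawn's loss to another flask.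
- The forecast gives violet > grey > green > blue, top 54 % (50 % to 58 %) and low 25 % (22 % to 29 %), holding that “the percentage falls as concentration rises”.
- The flasks give violet > grey > green > blue, with violet at 48.8 % and blue at 23.9 %. My blue stands 0.30 points above its result, and my violet 5 points above.

    substrate ⇌ ring (K = 2.70, k = 0.123 min⁻¹)
    2 substrate → open dimer (k = 0.249 M⁻¹ min⁻¹)
    substrate + ring → side product (k = 0.110 M⁻¹ min⁻¹)
    crystals ⇌ ring, rate k4*(cs4 - [ring]) while solid is left; crystals form when [ring] > cs4 (solubility = 31.0 mM, k = 0.0996 min⁻¹)

- At the start of blue, the step to open dimer uses substrate 4.9 times as fast as the forward step to ring. In blue, half of the dimer step's turnover up to 2.0 h is done by 0.938 min.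
- Take the neighbour of blue charged with 3.0 M. The ring scale gives 0.396 M, or 13.2 % of its charge, and the flask gives 13.1 %.

Readings and results were generated by integration with constants of no real substance, noise included.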